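Its constants are made up.

The product is no final resting place in these flasks, since the second step runs back. The way out of the intermediate without return is the third step, its decomposition, and the intermediate standing at the end or outlet is what is asked.

    starting material + partner ⇌ intermediate (K1 = 709 M⁻¹, k1 = 397 M⁻¹ s⁻¹)
    intermediate ⇌ product + released group (K2 = 1.81 × 10⁻⁴ M, k2 = 0.127 s⁻¹)
    intermediate → decomposed reagent (k3 = 0.121 s⁻¹)
    starting material + protic impurity → quenched substrate (k4 = 42700 M⁻¹ s⁻¹)

| flask | starting material | partner | protic impurity | time | remark |
|---|---|---|---|---|---|
| east | 5.0 × 10⁻⁴ M | 1.50 mM | 0.0100 mM | 12 s | a closed flask charged with all of it at once and left for 12 s |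
| north-east | 5.0 × 10⁻⁴ M | 1.50 mM | 0.0100 mM |  | a single well-mixed tank run continuously and read at steady state, 12 s in it on average |
| north-west | 5.0 × 10⁻⁴ M (fed, over 9.60 s) | 1.50 mM | 0.0100 mM | 12 s | a stirred flask in which starting material is dosed at a steady rate over 9.60 s without added volume, worked up at 12 s |
| west | 5.0 × 10⁻⁴ M | 1.50 mM | 0.0100 mM | 12 s | plug flow through a tube for 12 s, no back-mixing |

1. the set-up with the highest amount of intermediate at the outlet or at the end, in percent of the starting material put in ("none" if the first two lie within 2 percentage points) (east / north-east / north-west / west / none)
2. amount of intermediate at the outlet or at the end, in percent of the starting material put in, east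
3. amount of intermediate at the outlet or at the end, in percent of the starting material put in, north-east
4. amount of intermediate at the outlet or at the end, in percent of the starting material put in, north-west
5. amount of intermediate at the outlet or at the end, in percent of the starting material put in, west

- the stated concentrations are those of everything mixed, before any reaction; amounts are the same in each set-up
- the feed brings no volume worth counting
- run time (east): 12 s

The protic impurity, charged at 2.00% of the starting material, takes that much one for one, so 98.0% remains for the partner. The first step relaxes in 0.865 s, faster than the 4.03 s in which the intermediate leaves by its two exits. So starting material and intermediate form one pool (a pre-equilibrium), and with the partner as charged the intermediate holds a share f = 51.5% of it.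

But the second and third constants, 0.127 s⁻¹ and 0.121 s⁻¹, lie close, and product can return. Taking the product as returned gives the drain constant λ, the third constant times f, 0.0624 s⁻¹; taking it as lost gives 0.128 s⁻¹. So the reckoning by hand brackets east, where the whole charge ages 12 s, below 23.9% and above 10.9%.

West, as plug flow, ages the same. The vessels part by the ages in the charge: survival against λ is 0.473 in east and west, 0.572 in the tank, whose contents have spread ages around a stay of 12 s on average, and 0.638 in the dosed flask, whose charge is on average 7.20 s old at work-up. So the reckoning names north-west.

The forecast gives 16.1% for east, 19.1% for north-east, 22.6% for north-west and 16.1% for west, and names north-west: “Dosing gives the most, because its intermediate was formed later.”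

The flask gives north-west, with 22.8% there, 19.1% in north-east, 16.5% in east and 16.5% in west. The north-west figure moves by 5 points with the partner at 0.908 mM or 3.60 mM, all other amounts and the time held. The ratio of north-west to east reads 1.38, and λ over the difference in age gives 1.35. Carried 8.00 s further, λ takes north-west to 13.8%, and the same flask read at 20 s stands at 14.3%.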